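I had 3 questions about this flask, and 2 of them were one quantity at two times: the excess of Zu over Qa.

common to all: Wu 0.069 M; Ze 0.069 M
- eta: Ym 0.39 M; Jy 1.7 mM; run made earlier
- delta: Ym 0.61 M; Jy 1.7 mM; run made earlier
- gamma: Ym 0.276 M; Jy 0.85 mM; run made earlier
- flask: Ym 0.276 M; Jy 1.7 mM; time 2.0 min

| run | time / s | Zu / % | Qa / % | Wu / % |
|---|---|---|---|---|
| eta | 10.0 | 0 | 0.1 | 49.6 |
| eta | 20.0 | 0 | 0.4 | 49.4 |
| eta | 40.0 | 1.5 | 0.3 | 48.6 |
| eta | 90.0 | 3.2 | 1.6 | 46.4 |
| delta | 12.0 | 0.2 | 0 | 49.4 |
| delta | 30.0 | 0.8 | 0 | 49.1 |
| delta | 60.0 | 2.2 | 0.8 | 47.9 |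
| delta | 90.0 | 3.6 | 1.3 | 46.6 |
| gamma | 12.0 | 0.1 | 0.3 | 49.7 |
| gamma | 30.0 | 1.1 | 0.1 | 49.4 |
| gamma | 60.0 | 2.6 | 1.4 | 47.9 |
| gamma | 90.0 | 2.7 | 1.7 | 45.9 |

(readings scatter by 0.3 percentage points)

- Ux is single-handed; Wu and Ze are mirror images of each other, charged as a racemate, each of them at the stated concentration
- Ym is a solid; its amount is given per volume of the solution
- the earlier runs were read with a standard deviation of 0.3 percentage points
- at the start none of Ym is in solution
- an excess is below zero if the other one leads
- the handed part of Ux does not stay in what it makes, so the products of the two hands are mirror images too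

- excess of Zu over Qa in the product at 12 s
- excess of Zu over Qa in the product at 2.0 min
- part of the Wu and Ze charged together that has reacted at 2.0 min

Wu and Ze were charged as a racemate and Zu and Qa are mirror images, so I set the zero of my scale at the symmetric case. My first extreme was a product that kept its hand once made, kinetic control: there the excess changed with the using up of Wu and Ze and with nothing else. My second was a product whose hands had reached balance, thermodynamic control: there the excess was zero. The flask had to lie between them, and the readings had to place it.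

Single early readings were poor against a scatter of 0.3 percentage points, so I pooled the three runs, whose Ym ran from 0.276 M to 0.61 M. Up to 40.0 s, Zu summed to 3.70% and Qa to 1.20%. The early excess, the difference of these sums over their total, came to 51.0%, a rough reading, with a selectivity factor near 3.08. The sums at 60.0 s and 90.0 s gave a lower 35.5%, so I read a slide towards zero. I committed to about 51.0% at 12 s and to something below 35.5% at 2.0 min.

The forecast gave 38% and 35%, with 6.8% reacted; of the early figure it said “within noise, so I assume a similar selectivity”. We parted at 12 s.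

The flask gave 48.9% at 12 s, 40.9% at 1.00 min and 32.6% at 2.0 min, with 6.69% reacted.

    Zu ⇌ Qa (k = 0.00400 /s)
    Ym ⇌ Ux, rate k2*(cs2 - [Ux]) while solid is left; crystals form when [Ux] > cs2 (solubility = 14.0 mM, k = 0.00640 /s)
    2 Jy → Qi (k = 100 /M/s)
    Ux + Ze → Qa (k = 0.360 /M/s)
    Ux + Wu → Zu (k = 1.10 /M/s)
    Wu + Jy ⇌ Ze + Jy, rate k6*[Jy]*[Wu] forward; the back reaction follows from the equilibrium constant (k = 2.00 /M/s)

At 2.0 min this flask stood at 63.9% of my pooled reading of the early excess. I carried both figures to a neighbouring flask, the same but for 0.11 M of Ym, a charge below every pooled run, and reckoned 51.0% at 12 s and that same share later. The neighbour gave 48.9% and 32.6%, which is 63.9% of that pooled reading, with 6.69% reacted and its solid Ym at 90.8% of its charge.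

The numbers in the tables are simulated from invented constants.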